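## Structural features

The target is a flavonol, a 4H-chromen-4-one in which benzene ring A and pyranone ring C share the C4a–C8a bond and a 4-hydroxyphenyl ring B is attached to C2 by a single C–C bond; it has no stereocentre. Four oxygen functions sit on the periphery: O3 as a hydrogen sulfate, O5 as a hydroxyl held to the C4 carbonyl by a hydrogen bond, and free hydroxyls at O7 and O4′. The sulfate monoester on the enolic O3 is the fragile group, since acid cleaves it and every compound that carries it is an involatile salt, so it has to be made close to the end. The real difficulty is therefore not the carbon skeleton but the addressing of O3 among four hydroxyls, of which O7 and O4′ are the more acidic and the more easily sulfated. Ring C is a 3-oxy-4-pyranone with an aryl group on the carbon next to the ring oxygen, which is the pattern of kojic acid after arylation of its free CH next to oxygen, and the enol oxygen of kojic acid can carry a benzyl group of its own from the second step on. Ring A carries O5, O7 and O1 in a 1,3,5 relationship around C4a, and the key step exploits exactly this: a ketene built on the C4a=C8a bond of the pyranone supplies C8 and C5, a silyloxyalkyne supplies C6 and C7, and the resorcinol pattern results with O5 born free and chelated and O7 born as a silyl ether. Each of the four oxygens thus arrives with a different status, and no polyphenol has to be protected selectively.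

## Logic of the disconnections

**22 ⇒ 20.** The silyl groups are put back on O7 and O4′ and the proton is exchanged for an ammonium counter-ion. Cutting here means the sulfate is carried through one operation only and the last isolated intermediate is a lipophilic salt that can be chromatographed. The forward step needs a fluoride source that leaves the S–O ester alone and introduces no cation that is hard to remove; an amine hydrofluoride followed by an acidic resin meets both demands.

**20 ⇒ 19.** The O3–S bond is cut. In 19 only two hydroxyls are free, and one of them, O5, is locked to the C4 carbonyl by a strong hydrogen bond, so the sulfation has one reactive site. The demand is that both aryl silyl ethers survive an amine–SO3 complex, because a freed O7 or O4′ would be sulfated faster than O3.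

**19 ⇒ 18.** The O3–CH2Ph bond is cut. Benzyl sits on O3 alone and can be removed by hydrogenolysis, which is neutral and should spare the silyl ethers and the C2=C3 bond. The forward step must not be run in an alcohol, where Pd/C tends to strip silyl ethers.

**18 ⇒ 10 + 14.** Four bonds of ring A are cut: C8–C8a, C4a–C5, C5–C6 and C7–C8. This removes the whole of ring A with both of its oxygens and leaves a monocyclic pyranone and a two-carbon alkyne, so no symmetrical triphenol has to be protected or acylated. The forward step places three demands. The alkyne must add with its CH carbon to the ketene carbon, the 6π closure must take place onto the pyranone CH, and light must be absorbed by the diazo chromophore and not by the 3-benzyloxy-4-pyranone or by the flavone that forms, since an excited C4 carbonyl could abstract hydrogen from the OCH2Ph group. For that reason long-wavelength light and a flow reactor are specified.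

**10 ⇒ 8.** The C=N2 bond is cut. The diazo group is put in by diazo transfer onto the methyl ketone after activation as 9. This avoids the explosive and toxic C1 diazoalkane that an acid chloride route would need, and with it the hexavalent chromium oxidation that leads to the acid. The demand is clean C-acylation of a single enolate; 8 has no other enolisable position.

**8 ⇒ 5 (through 7 and 6).** The C–CH3 bond and two oxidation levels are removed. The carbon that becomes C5 of the target is the hydroxymethyl carbon of 5, and the methyl group becomes C8. The sequence costs one step more than an acid chloride route but uses only MnO2 and MeMgBr. The organomagnesium reagent has to choose the aldehyde over the C4 carbonyl and over conjugate addition to the pyranone.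

**5 ⇒ 3 + 4.** The C2–C1′ bond between ring C and ring B is cut as a cross-coupling. Ring B arrives in one convergent step with its phenol already silylated. The coupling is placed before all carbonyl chemistry because the C–I bond would not survive organometallic reagents or strong base. It must outrun hydrolysis of the vinylogous acyl iodide and must spare the aryl silyl ether.

**3 ⇒ 1 (through 2).** The O–CH2Ph and C–I bonds are cut. 1 is a cheap fermentation product that already holds the pyranone, the future O3 and the carbon for C5. The iodination has to go to the one CH that is ortho to the enol hydroxyl, and the benzylation has to choose the acidic enol hydroxyl over the primary alcohol.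

**14 ⇒ 11 + 12.** The O–Si bond and the C≡C bond are cut. 14 is not an article of commerce; it is made in one flask from 11, a C1 carbenoid and 12 through 13. The demand is O-silylation of 13 and no metalation of its acetylenic CH.

## Other disconnections considered

Alternative 1: The cut is the C3–C4 bond of ring C. In the forward direction a carbene generated from a triazolium salt and an amidine base would join the two formyl carbons of rac-2-[3,5-bis(benzyloxy)-2-formylphenoxy]-2-[4-(benzyloxy)phenyl]acetaldehyde A1 in an intramolecular crossed benzoin reaction. The product would be rac-(2R,3R)-5,7-bis(benzyloxy)-2-[4-(benzyloxy)phenyl]-3-hydroxychroman-4-one A2.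
- In favour: the conditions are mild and metal-free, rings A and B are bought, and O3 is born as the only free hydroxyl. All other oxygens carry benzyl, so the end game can be sulfation followed by hydrogenolysis, which a sulfate tolerates.
- Against: A2 is at the flavanonol oxidation level, so two stereocentres are made only to be erased by a dehydrogenation to 5,7-bis(benzyloxy)-2-[4-(benzyloxy)phenyl]-3-hydroxy-4H-chromen-4-one A3. The acyl anion equivalent would have to form at the aromatic aldehyde of A1, which is electron-rich and flanked by two ortho substituents, while the aliphatic aldehyde is the more accessible. Reaction at the aliphatic aldehyde would close the ring the other way round, with the ketone at C3 and the hydroxyl at C4. A1 is also an enolisable α-aryloxy aldehyde that is unlikely to store well.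
- Comparison: on structure the alternative closes ring C between bought rings, whereas the chosen plan builds ring A with its oxygens at the right oxidation level. On mechanism it rests on polarity reversal whose site selectivity is open, against a pericyclic cascade whose regiochemistry is set by the polarisation of the alkyne. In step economy it is the better by an estimated three steps, and its benzyl-only end game is more robust than the silyl ether end game of the chosen plan.

Alternative 2: The cuts are C3–C4 and O1–C8a. The lithium enolate of 1-[4-(benzyloxy)phenyl]-2-(methoxymethoxy)ethan-1-one A4 would be acylated at carbon by 2,4,6-trifluorobenzoyl chloride A5. Warming with a carbonate base would then let the enol oxygen displace an ortho fluoride to give 2-[4-(benzyloxy)phenyl]-5,7-difluoro-3-(methoxymethoxy)-4H-chromen-4-one A6.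
- In favour: two bonds form in one flask from simple partners, the two ortho fluorines of A5 are equivalent so there is no regiochemical question, the chemistry is ionic and scalable, and O3 is masked by an acetal that is orthogonal to benzyl.
- Against: ring A arrives in A6 with fluorine where oxygen is needed. Two substitutions by a benzylic alkoxide would be required to reach 5,7-bis(benzyloxy)-2-[4-(benzyloxy)phenyl]-3-(methoxymethoxy)-4H-chromen-4-one A7. The second is slowed by the donor installed in the first, and it competes with attack of the alkoxide at C2 and opening of ring C. O-acylation of the enolate of A4 is a further leak. Acid would then free O3 of A7 to give A3 for sulfation and hydrogenolysis.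
- Comparison: on structure the chosen plan delivers O5 and O7 directly and already differentiated, which is its advantage. On mechanism the alternative relies on a Claisen-type acylation and an addition–elimination at an activated arene, both well understood and at least the equal of a photochemical cascade in predictability. In step economy (an estimated seven to eight steps), in the absence of diazo compounds and light, and in ease of scale-up, this alternative is the better.

Alternative 3: The cuts are C4–C4a and O1–C2. Phloroglucinol A8 and rac-ethyl 2-(benzyloxy)-3-(4-hydroxyphenyl)-3-oxopropanoate A9 would be heated together without solvent or catalyst. Two condensations should then give 3-(benzyloxy)-5,7-dihydroxy-2-(4-hydroxyphenyl)-4H-chromen-4-one A10.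
- In favour: this is the most direct construction. Ring A is bought intact as A8, no protecting group is needed on it, and O3 is the only oxygen that carries benzyl.
- Against: the union of a phenol with a β-keto ester can also take the Pechmann course to the isomeric lactone, and the oxygen substituent on the central carbon of A9 may shift that balance. The temperatures needed may cause debenzylation of A9 or C-benzylation of A8. A10 still needs O7 and O4′ masked, for instance as 3-(benzyloxy)-7-(tert-butyldimethylsilyloxy)-2-[4-(tert-butyldimethylsilyloxy)phenyl]-5-hydroxy-4H-chromen-4-one A11, before the same three closing operations as in the chosen plan.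
- Comparison: in step economy this alternative is clearly the better (an estimated seven steps against twelve), and it is the equal of the chosen plan in the end game. On structure it uses ring A as bought, which is simpler than building it. On mechanism the chosen plan is better only in that the place of every oxygen follows from the cascade, with no ambiguity between the two modes of condensation, and in that O7 and O4′ emerge protected without a selective silylation.

Key step: step 9

Assumption: the target is taken as the free hydrogen sulfate that its SMILES shows; it is released by a final cation exchange and would be converted to a salt for storage.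

## Steps

Step 1
Reactants: 1 kojic acid
Product: 2 5-hydroxy-2-(hydroxymethyl)-6-iodo-4H-pyran-4-one
Conditions: I2, Na2CO3, H2O, 0 °C to rt
Reagents that add atoms: iodine, II
Why: Electrophilic iodination of the enolate of a 5-hydroxy-4-pyranone; the enol oxygen directs iodine to C6, the only CH ortho to it, the same site at which kojic acid takes part in Mannich and aldol reactions.

Step 2
Reactants: 2 5-hydroxy-2-(hydroxymethyl)-6-iodo-4H-pyran-4-one
Product: 3 5-(benzyloxy)-2-(hydroxymethyl)-6-iodo-4H-pyran-4-one
Conditions: BnBr, K2CO3, DMF, rt
Reagents that add atoms: benzyl bromide, BrCc1ccccc1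
Why: Williamson ether synthesis; carbonate deprotonates only the enolic hydroxyl, which has the acidity of a phenol, so the primary alcohol should stay free.

Step 3
Reactants: 3 5-(benzyloxy)-2-(hydroxymethyl)-6-iodo-4H-pyran-4-one; 4 4-(tert-butyldimethylsilyloxy)phenylboronic acid
Product: 5 3-(benzyloxy)-2-[4-(tert-butyldimethylsilyloxy)phenyl]-6-(hydroxymethyl)-4H-pyran-4-one
Conditions: Pd(PPh3)4 (cat.), K3PO4, dioxane/H2O, 70 °C
Reagents that add atoms: none
Why: Suzuki–Miyaura coupling; the C–I bond at the β-carbon of the vinylogous ester should add quickly to zerovalent palladium, and a phosphate base with little water limits hydrolysis of the iodide and loss of the aryl silyl ether.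

Step 4
Reactants: 5 3-(benzyloxy)-2-[4-(tert-butyldimethylsilyloxy)phenyl]-6-(hydroxymethyl)-4H-pyran-4-one
Product: 6 5-(benzyloxy)-6-[4-(tert-butyldimethylsilyloxy)phenyl]-4-oxo-4H-pyran-2-carbaldehyde
Conditions: MnO2, CH2Cl2, rt
Reagents that add atoms: none
Why: MnO2 oxidation of an allylic-type alcohol on an sp2 carbon of the pyranone; it should stop at the aldehyde and leave the benzyl and silyl ethers untouched.

Step 5
Reactants: 6 5-(benzyloxy)-6-[4-(tert-butyldimethylsilyloxy)phenyl]-4-oxo-4H-pyran-2-carbaldehyde
Product: 7 rac-3-(benzyloxy)-2-[4-(tert-butyldimethylsilyloxy)phenyl]-6-(1-hydroxyethyl)-4H-pyran-4-one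
Conditions: MeMgBr, THF, −78 °C
Reagents that add atoms: methylmagnesium bromide, C[Mg]Br
Why: Grignard addition to the aldehyde, which at −78 °C is far more electrophilic than the vinylogous-ester carbonyl C4; the carbinol centre forms as a racemate and is removed in step 6.

Step 6
Reactants: 7 rac-3-(benzyloxy)-2-[4-(tert-butyldimethylsilyloxy)phenyl]-6-(1-hydroxyethyl)-4H-pyran-4-one
Product: 8 6-acetyl-3-(benzyloxy)-2-[4-(tert-butyldimethylsilyloxy)phenyl]-4H-pyran-4-one
Conditions: MnO2, CH2Cl2, rt
Reagents that add atoms: none
Why: Second MnO2 oxidation of an allylic-type alcohol; it gives a methyl ketone whose only enolisable position is the acetyl group.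

Step 7
Reactants: 8 6-acetyl-3-(benzyloxy)-2-[4-(tert-butyldimethylsilyloxy)phenyl]-4H-pyran-4-one
Product: 10 3-(benzyloxy)-2-[4-(tert-butyldimethylsilyloxy)phenyl]-6-(diazoacetyl)-4H-pyran-4-one, via trifluoroacetyl diketone 9 (not isolated)
Conditions: LiN(SiMe3)2, THF, −78 °C; CF3CO2CH2CF3; aq. HCl; then 4-AcNHC6H4SO2N3, Et3N, H2O, MeCN, rt
Reagents that add atoms: 4-acetamidobenzenesulfonyl azide, CC(=O)Nc1ccc(cc1)S(=O)(=O)N=[N+]=[N-] (the two diazo nitrogens); 2,2,2-trifluoroethyl trifluoroacetate, O=C(OCC(F)(F)F)C(F)(F)F (trifluoroacetyl group, carried by 9 only)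
Why: Detrifluoroacetylative diazo transfer, a Regitz-type transfer to an activated ketone: the lithium enolate is C-acylated, and the 1,3-diketone takes the diazo group from the sulfonyl azide while the trifluoroacetyl group leaves as the N-sulfonyl amide. No diazomethane is needed, and the azide chosen is among the least shock-sensitive transfer reagents.

Step 8
Reactants: 11 ethyl formate; 12 triisopropylsilyl trifluoromethanesulfonate
Product: 14 (triisopropylsilyloxy)ethyne, via lithium ethynolate 13 (not isolated)
Conditions: CH2Br2, lithium 2,2,6,6-tetramethylpiperidide (LiTMP, 2 equiv), THF, −78 °C; 11; then n-BuLi (1 equiv), −78 to 0 °C; then 12, −78 °C to rt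
Reagents that add atoms: dibromomethane, BrCBr
Why: Kowalski ester homologation stopped at the ynolate: LiCHBr2 adds to the formate, and bromine–lithium exchange followed by a 1,2-hydride shift of the carbenoid gives the ynolate, which the bulky, hard silyl triflate should silylate at oxygen. One equivalent of n-BuLi is used so that the acetylenic CH of the ynolate is not metalated.

Step 9
Reactants: 10 3-(benzyloxy)-2-[4-(tert-butyldimethylsilyloxy)phenyl]-6-(diazoacetyl)-4H-pyran-4-one; 14 (triisopropylsilyloxy)ethyne
Product: 18 3-(benzyloxy)-2-[4-(tert-butyldimethylsilyloxy)phenyl]-5-hydroxy-7-(triisopropylsilyloxy)-4H-chromen-4-one, via pyranonylketene 15 (not isolated), via siloxycyclobutenone 16 (not isolated), via dienylketene 17 (not isolated)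
Conditions: 14 (excess), hν (ca. 440 nm LED), ClCH2CH2Cl, rt, flow reactor; then 80 °C
Reagents that add atoms: none
Why: Light absorbed in the long-wavelength band of the diazo ketone expels N2, and the pyranonyl group shifts to the former diazo carbon (Wolff rearrangement, C8–C8a) to give ketene 15, which is conjugated with the ring double bond of the pyranone that becomes C4a=C8a and so is a vinylketene. The electron-rich CH carbon of 14 attacks the ketene carbon in a (2+2) cycloaddition (C5–C6 and C7–C8) to give the racemic cyclobutenone 16. On warming, 16 opens reversibly by 4π electrocyclic cleavage to dienylketene 17, and the isomer with the pyranone turned toward the ketene closes ring A by a thermal 6π electrocyclisation onto the pyranone CH (C4a–C5); tautomerisation then gives the phenol. The closest known reaction is the Danheiser benzannulation in its photochemical diazo ketone form, which is established for unsaturated and heteroaryl diazo ketones with siloxyalkynes. No stereocentre remains, since the one centre of 16 becomes the sp2 carbon C8. The step needs regiocontrol in the cycloaddition, and the polarisation of the ynol ether secures it, placing the silyloxy group at C7, meta to the new C5 hydroxyl. The closure has only one site, because the other neighbour of the ketene-bearing carbon is the ring oxygen, and the pyranone double bond is only weakly aromatic and should take part readily. Near-visible light in a thin flow channel is chosen so that neither the 3-benzyloxy-4-pyranone nor the flavone product is excited and abstraction of hydrogen from OCH2Ph by the C4 carbonyl is avoided.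

Step 10
Reactants: 18 3-(benzyloxy)-2-[4-(tert-butyldimethylsilyloxy)phenyl]-5-hydroxy-7-(triisopropylsilyloxy)-4H-chromen-4-one
Product: 19 2-[4-(tert-butyldimethylsilyloxy)phenyl]-3,5-dihydroxy-7-(triisopropylsilyloxy)-4H-chromen-4-one
Conditions: H2 (1 atm), Pd/C, EtOAc, rt
Reagents that add atoms: none
Why: Hydrogenolysis of the benzyl ether; in ethyl acetate the aryl silyl ethers and the C2=C3 bond of the chromone are expected to persist, and O3 is freed as the only hydroxyl outside the strong six-membered chelate.

Step 11
Reactants: 19 2-[4-(tert-butyldimethylsilyloxy)phenyl]-3,5-dihydroxy-7-(triisopropylsilyloxy)-4H-chromen-4-one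
Product: 20 triethylammonium 2-[4-(tert-butyldimethylsilyloxy)phenyl]-5-hydroxy-4-oxo-7-(triisopropylsilyloxy)-4H-chromen-3-yl sulfate
Conditions: SO3·NEt3, Et3N, DMF, rt to 40 °C
Reagents that add atoms: sulfur trioxide–triethylamine complex, CC[N+](CC)(CC)S(=O)(=O)[O-]
Why: O-sulfation of an enolic hydroxyl with an amine–sulfur trioxide complex; O5–H is held in a six-membered hydrogen bond to the C4 carbonyl and should not react. Anhydrous amine conditions keep the silyl ethers in place, and the product is a lipophilic salt.

Step 12
Reactants: 20 triethylammonium 2-[4-(tert-butyldimethylsilyloxy)phenyl]-5-hydroxy-4-oxo-7-(triisopropylsilyloxy)-4H-chromen-3-yl sulfate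
Product: 22 kaempferol 3-O-sulfate (5,7-dihydroxy-2-(4-hydroxyphenyl)-4-oxo-4H-chromen-3-yl hydrogen sulfate), via triethylammonium kaempferol 3-sulfate 21 (not isolated)
Conditions: Et3N·3HF, THF/MeCN, rt; then sulfonic acid resin (H+ form), MeOH/H2O, 0 °C
Reagents that add atoms: none
Why: Fluoride cleaves both aryl silyl ethers (strong Si–F bond, acidic phenols as leaving groups) under nearly neutral conditions that an aryl sulfate monoester should tolerate; the acidic resin then exchanges triethylammonium for a proton in the cold.

## Compound list

1 | kojic acid (5-hydroxy-2-(hydroxymethyl)-4H-pyran-4-one) | OCc1cc(=O)c(O)co1 | starting material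
2 | 5-hydroxy-2-(hydroxymethyl)-6-iodo-4H-pyran-4-one | OCc1cc(=O)c(O)c(I)o1 | intermediate
3 | 5-(benzyloxy)-2-(hydroxymethyl)-6-iodo-4H-pyran-4-one | OCc1cc(=O)c(OCc2ccccc2)c(I)o1 | intermediate
4 | 4-(tert-butyldimethylsilyloxy)phenylboronic acid | CC(C)(C)[Si](C)(C)Oc1ccc(B(O)O)cc1 | starting material
5 | 3-(benzyloxy)-2-[4-(tert-butyldimethylsilyloxy)phenyl]-6-(hydroxymethyl)-4H-pyran-4-one | OCc1cc(=O)c(OCc2ccccc2)c(-c2ccc(O[Si](C)(C)C(C)(C)C)cc2)o1 | intermediate
6 | 5-(benzyloxy)-6-[4-(tert-butyldimethylsilyloxy)phenyl]-4-oxo-4H-pyran-2-carbaldehyde | O=Cc1cc(=O)c(OCc2ccccc2)c(-c2ccc(O[Si](C)(C)C(C)(C)C)cc2)o1 | intermediate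
7 | rac-3-(benzyloxy)-2-[4-(tert-butyldimethylsilyloxy)phenyl]-6-(1-hydroxyethyl)-4H-pyran-4-one | CC(O)c1cc(=O)c(OCc2ccccc2)c(-c2ccc(O[Si](C)(C)C(C)(C)C)cc2)o1 | intermediate
8 | 6-acetyl-3-(benzyloxy)-2-[4-(tert-butyldimethylsilyloxy)phenyl]-4H-pyran-4-one | CC(=O)c1cc(=O)c(OCc2ccccc2)c(-c2ccc(O[Si](C)(C)C(C)(C)C)cc2)o1 | intermediate
9 | 1-{5-(benzyloxy)-6-[4-(tert-butyldimethylsilyloxy)phenyl]-4-oxo-4H-pyran-2-yl}-4,4,4-trifluorobutane-1,3-dione | O=C(CC(=O)C(F)(F)F)c1cc(=O)c(OCc2ccccc2)c(-c2ccc(O[Si](C)(C)C(C)(C)C)cc2)o1 | intermediate
10 | 3-(benzyloxy)-2-[4-(tert-butyldimethylsilyloxy)phenyl]-6-(diazoacetyl)-4H-pyran-4-one | [N-]=[N+]=CC(=O)c1cc(=O)c(OCc2ccccc2)c(-c2ccc(O[Si](C)(C)C(C)(C)C)cc2)o1 | intermediate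
11 | ethyl formate | CCOC=O | starting material
12 | triisopropylsilyl trifluoromethanesulfonate | CC(C)[Si](OS(=O)(=O)C(F)(F)F)(C(C)C)C(C)C | starting material
13 | lithium ethynolate | [Li+].[O-]C#C | intermediate
14 | (triisopropylsilyloxy)ethyne | C#CO[Si](C(C)C)(C(C)C)C(C)C | intermediate
15 | 2-{5-(benzyloxy)-6-[4-(tert-butyldimethylsilyloxy)phenyl]-4-oxo-4H-pyran-2-yl}ethen-1-one (ketene) | O=C=Cc1cc(=O)c(OCc2ccccc2)c(-c2ccc(O[Si](C)(C)C(C)(C)C)cc2)o1 | intermediate
16 | rac-4-{5-(benzyloxy)-6-[4-(tert-butyldimethylsilyloxy)phenyl]-4-oxo-4H-pyran-2-yl}-3-(triisopropylsilyloxy)cyclobut-2-en-1-one | O=C1C=C(O[Si](C(C)C)(C(C)C)C(C)C)C1c1cc(=O)c(OCc2ccccc2)c(-c2ccc(O[Si](C)(C)C(C)(C)C)cc2)o1 | intermediate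
17 | (3E)-4-{5-(benzyloxy)-6-[4-(tert-butyldimethylsilyloxy)phenyl]-4-oxo-4H-pyran-2-yl}-3-(triisopropylsilyloxy)buta-1,3-dien-1-one | O=C=C/C(O[Si](C(C)C)(C(C)C)C(C)C)=C\c1cc(=O)c(OCc2ccccc2)c(-c2ccc(O[Si](C)(C)C(C)(C)C)cc2)o1 | intermediate
18 | 3-(benzyloxy)-2-[4-(tert-butyldimethylsilyloxy)phenyl]-5-hydroxy-7-(triisopropylsilyloxy)-4H-chromen-4-one | O=c1c(OCc2ccccc2)c(-c2ccc(O[Si](C)(C)C(C)(C)C)cc2)oc2cc(O[Si](C(C)C)(C(C)C)C(C)C)cc(O)c12 | intermediate
19 | 2-[4-(tert-butyldimethylsilyloxy)phenyl]-3,5-dihydroxy-7-(triisopropylsilyloxy)-4H-chromen-4-one | O=c1c(O)c(-c2ccc(O[Si](C)(C)C(C)(C)C)cc2)oc2cc(O[Si](C(C)C)(C(C)C)C(C)C)cc(O)c12 | intermediate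
20 | triethylammonium 2-[4-(tert-butyldimethylsilyloxy)phenyl]-5-hydroxy-4-oxo-7-(triisopropylsilyloxy)-4H-chromen-3-yl sulfate | CC[NH+](CC)CC.[O-]S(=O)(=O)Oc1c(-c2ccc(O[Si](C)(C)C(C)(C)C)cc2)oc2cc(O[Si](C(C)C)(C(C)C)C(C)C)cc(O)c2c1=O | intermediate
21 | triethylammonium 5,7-dihydroxy-2-(4-hydroxyphenyl)-4-oxo-4H-chromen-3-yl sulfate | CC[NH+](CC)CC.[O-]S(=O)(=O)Oc1c(-c2ccc(O)cc2)oc2cc(O)cc(O)c2c1=O | intermediate
22 | kaempferol 3-O-sulfate (5,7-dihydroxy-2-(4-hydroxyphenyl)-4-oxo-4H-chromen-3-yl hydrogen sulfate) | O=c1c(OS(=O)(=O)O)c(-c2ccc(O)cc2)oc2cc(O)cc(O)c12 | target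

## Step count and least certain steps

Total: 12 steps. Longest linear sequence: 11 steps (steps 1 to 7 and 9 to 12 from kojic acid); step 8 is a one-step side branch.

**Step 9 (key step).** The most likely failure is on the photochemical side. The pyranone or the flavone product may compete for the light, followed by hydrogen abstraction from the benzylic CH2 or rearrangement of the pyranone. Alternatively, the acyl carbene may be lost to insertion or cyclopropenation because the migrating carbon is an electron-poor vinylogous ester carbon and may shift slowly. Acylation of the newly formed phenol by a second ketene is a further drain.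
Fallback, from 10 back to 18, with the ketene made in the dark: a Wolff rearrangement catalysed by AgO2CPh and Et3N in wet THF (Arndt–Eistert conditions) should give {5-(benzyloxy)-6-[4-(tert-butyldimethylsilyloxy)phenyl]-4-oxo-4H-pyran-2-yl}acetic acid F1. Oxalyl chloride with a trace of DMF converts it to {5-(benzyloxy)-6-[4-(tert-butyldimethylsilyloxy)phenyl]-4-oxo-4H-pyran-2-yl}acetyl chloride F2. Dehydrochlorination of F2 with Et3N in the presence of 14 generates ketene 15 without light, and warming to 80 °C should lead through 16 and 17 to 18.

**Step 8.** The formate stage may take up a second LiCHBr2, and the acidic CH of the ynolate may be metalated, so that silylation goes to carbon and ends in a silylketene. The product is also volatile and sensitive to moisture, so losses on isolation are likely.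
Fallback, from 12 back to 18: Me3SiC≡CLi is oxidised with LiOOt-Bu to lithium 2-(trimethylsilyl)ethynolate F3, which has no acidic CH, and O-silylation with the bulky triflate 12 gives 1-(triisopropylsilyloxy)-2-(trimethylsilyl)ethyne F4. The benzannulation of 10 with F4 under the conditions of step 9 should give 3-(benzyloxy)-2-[4-(tert-butyldimethylsilyloxy)phenyl]-5-hydroxy-7-(triisopropylsilyloxy)-6-(trimethylsilyl)-4H-chromen-4-one F5. Ipso-protodesilylation of the electron-rich C6 position with CF3CO2H in CH2Cl2 at 0 °C then leads to 18.

**Step 5.** The Grignard reagent may add to the C4 carbonyl or in conjugate fashion to the pyranone, or it may cleave the aryl silyl ether.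
Fallback, from 5 back to 10, bypassing steps 4 to 7: oxidation with TEMPO and PhI(OAc)2 in aqueous MeCN gives 5-(benzyloxy)-6-[4-(tert-butyldimethylsilyloxy)phenyl]-4-oxo-4H-pyran-2-carboxylic acid F6. Oxalyl chloride gives 5-(benzyloxy)-6-[4-(tert-butyldimethylsilyloxy)phenyl]-4-oxo-4H-pyran-2-carbonyl chloride F7, and acylation of Me3SiCHN2 in MeCN at 0 °C gives 10. This is two steps shorter but uses a toxic diazoalkane, although not an explosive one, and is held in reserve for that reason.

**Step 11.** The O7 silyl ether may be lost under amine base in DMF, and the freed phenol would then be sulfated as well. The O3–H, which is weakly hydrogen-bonded to the C4 carbonyl, may also react sluggishly.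
Fallback, from 19 back to 20, with a protected sulfate: 2,2,2-trichloroethyl chlorosulfate with Et3N and DMAP in THF at 0 °C should give the neutral, chromatographable diester 2-[4-(tert-butyldimethylsilyloxy)phenyl]-5-hydroxy-4-oxo-7-(triisopropylsilyloxy)-4H-chromen-3-yl 2,2,2-trichloroethyl sulfate F8. Reductive removal of the trichloroethyl group with Zn and HCO2NH4 in MeOH gives ammonium 2-[4-(tert-butyldimethylsilyloxy)phenyl]-5-hydroxy-4-oxo-7-(triisopropylsilyloxy)-4H-chromen-3-yl sulfate F9. Evaporation from methanolic Et3N exchanges ammonia for triethylamine and gives 20. Loss of a silyl group after the diester stage is harmless, because the sulfate is already in place.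

## Further compounds

F1 | step 9 | {5-(benzyloxy)-6-[4-(tert-butyldimethylsilyloxy)phenyl]-4-oxo-4H-pyran-2-yl}acetic acid | OC(=O)Cc1cc(=O)c(OCc2ccccc2)c(-c2ccc(O[Si](C)(C)C(C)(C)C)cc2)o1
F2 | step 9 | {5-(benzyloxy)-6-[4-(tert-butyldimethylsilyloxy)phenyl]-4-oxo-4H-pyran-2-yl}acetyl chloride | ClC(=O)Cc1cc(=O)c(OCc2ccccc2)c(-c2ccc(O[Si](C)(C)C(C)(C)C)cc2)o1
F3 | step 8 | lithium 2-(trimethylsilyl)ethynolate | [Li+].[O-]C#C[Si](C)(C)C
F4 | step 8 | 1-(triisopropylsilyloxy)-2-(trimethylsilyl)ethyne | C[Si](C)(C)C#CO[Si](C(C)C)(C(C)C)C(C)C
F5 | step 8 | 3-(benzyloxy)-2-[4-(tert-butyldimethylsilyloxy)phenyl]-5-hydroxy-7-(triisopropylsilyloxy)-6-(trimethylsilyl)-4H-chromen-4-one | O=c1c(OCc2ccccc2)c(-c2ccc(O[Si](C)(C)C(C)(C)C)cc2)oc2cc(O[Si](C(C)C)(C(C)C)C(C)C)c([Si](C)(C)C)c(O)c12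
F6 | step 5 | 5-(benzyloxy)-6-[4-(tert-butyldimethylsilyloxy)phenyl]-4-oxo-4H-pyran-2-carboxylic acid | OC(=O)c1cc(=O)c(OCc2ccccc2)c(-c2ccc(O[Si](C)(C)C(C)(C)C)cc2)o1
F7 | step 5 | 5-(benzyloxy)-6-[4-(tert-butyldimethylsilyloxy)phenyl]-4-oxo-4H-pyran-2-carbonyl chloride | ClC(=O)c1cc(=O)c(OCc2ccccc2)c(-c2ccc(O[Si](C)(C)C(C)(C)C)cc2)o1
F8 | step 11 | 2-[4-(tert-butyldimethylsilyloxy)phenyl]-5-hydroxy-4-oxo-7-(triisopropylsilyloxy)-4H-chromen-3-yl 2,2,2-trichloroethyl sulfate | ClC(Cl)(Cl)COS(=O)(=O)Oc1c(-c2ccc(O[Si](C)(C)C(C)(C)C)cc2)oc2cc(O[Si](C(C)C)(C(C)C)C(C)C)cc(O)c2c1=O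
F9 | step 11 | ammonium 2-[4-(tert-butyldimethylsilyloxy)phenyl]-5-hydroxy-4-oxo-7-(triisopropylsilyloxy)-4H-chromen-3-yl sulfate | [NH4+].[O-]S(=O)(=O)Oc1c(-c2ccc(O[Si](C)(C)C(C)(C)C)cc2)oc2cc(O[Si](C(C)C)(C(C)C)C(C)C)cc(O)c2c1=O
A1 | alternative 1 | rac-2-[3,5-bis(benzyloxy)-2-formylphenoxy]-2-[4-(benzyloxy)phenyl]acetaldehyde | O=CC(Oc1cc(OCc2ccccc2)cc(OCc2ccccc2)c1C=O)c1ccc(OCc2ccccc2)cc1
A2 | alternative 1 | rac-(2R,3R)-5,7-bis(benzyloxy)-2-[4-(benzyloxy)phenyl]-3-hydroxychroman-4-one (trans, one enantiomer drawn) | C(c1ccccc1)Oc1ccc(cc1)[C@@H]1[C@H](C(=O)c2c(OCc3ccccc3)cc(OCc3ccccc3)cc2O1)O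
A3 | alternative 1 | 5,7-bis(benzyloxy)-2-[4-(benzyloxy)phenyl]-3-hydroxy-4H-chromen-4-one | O=c1c(O)c(-c2ccc(OCc3ccccc3)cc2)oc2cc(OCc3ccccc3)cc(OCc3ccccc3)c12
A4 | alternative 2 | 1-[4-(benzyloxy)phenyl]-2-(methoxymethoxy)ethan-1-one | COCOCC(=O)c1ccc(OCc2ccccc2)cc1
A5 | alternative 2 | 2,4,6-trifluorobenzoyl chloride | O=C(Cl)c1c(F)cc(F)cc1F
A6 | alternative 2 | 2-[4-(benzyloxy)phenyl]-5,7-difluoro-3-(methoxymethoxy)-4H-chromen-4-one | O=c1c(OCOC)c(-c2ccc(OCc3ccccc3)cc2)oc2cc(F)cc(F)c12
A7 | alternative 2 | 5,7-bis(benzyloxy)-2-[4-(benzyloxy)phenyl]-3-(methoxymethoxy)-4H-chromen-4-one | O=c1c(OCOC)c(-c2ccc(OCc3ccccc3)cc2)oc2cc(OCc3ccccc3)cc(OCc3ccccc3)c12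
A8 | alternative 3 | phloroglucinol (benzene-1,3,5-triol) | Oc1cc(O)cc(O)c1
A9 | alternative 3 | rac-ethyl 2-(benzyloxy)-3-(4-hydroxyphenyl)-3-oxopropanoate | CCOC(=O)C(OCc1ccccc1)C(=O)c1ccc(O)cc1
A10 | alternative 3 | 3-(benzyloxy)-5,7-dihydroxy-2-(4-hydroxyphenyl)-4H-chromen-4-one | O=c1c(OCc2ccccc2)c(-c2ccc(O)cc2)oc2cc(O)cc(O)c12
A11 | alternative 3 | 3-(benzyloxy)-7-(tert-butyldimethylsilyloxy)-2-[4-(tert-butyldimethylsilyloxy)phenyl]-5-hydroxy-4H-chromen-4-one | O=c1c(OCc2ccccc2)c(-c2ccc(O[Si](C)(C)C(C)(C)C)cc2)oc2cc(O[Si](C)(C)C(C)(C)C)cc(O)c12
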